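The numbers in the tables come from a simulation with made-up constants; scatter was added.

The midnight run is our guide to this flask, which holds the same starting material but less reagent in the second phase.

- midnight: starting material 0.38 M; reagent in the second phase 1.2 equiv; run made earlier
- flask: starting material 0.38 M; reagent in the second phase 0.800 equiv; time 2.0 min; volume of the second phase over the first 1.0

midnight run (percent of the starting material charged)

| time / s | target / % | starting material / % |
|---|---|---|
| 10.0 | 3.2 | 84.4 |
| 20.0 | 5.7 | 70.9 |
| 25.0 | 8.4 | 65.2 |
| 40.0 | 15.4 | 51.6 |

(each reading ± 1 percentage point)

- in the second phase: reagent in the second phase; everything else is in the first
- charges count per volume of the first phase; a concentration in a rate is the amount of a species over the volume of its own phase; every rate counts per litre of the first phase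
- the earlier runs hold the two phases in the same ratio of volumes as the flask asked about

* target at 2.0 min, in percent of the starting material charged
* the change that raises the amount of target at 2.0 min, in percent of the starting material charged most ("none" if none brings more than 2 percentage points) (zeta / gamma / none)
* amount of target at 2.0 min, in percent of the starting material charged, after zeta

- zeta: doubling the transfer coefficient of the reagent in the second phase, all else as stated
- gamma: doubling the amount of reagent in the second phase, all else as stated

By 40.0 s the midnight run has lost 48.4 % of its starting material, yet target reads 15.4 %. So part of the loss goes elsewhere, and at that reading we read 31.8 % as the target share, the selectivity: target formed over starting material lost. But a share needs a loss to act on. In the midnight run the starting material falls roughly first order, at a read 0.992 min⁻¹, so for this flask by 2.0 min we reckon 86.3 % lost. That makes our own estimate for this flask 27.4 %, uncorrected for the smaller charge of reagent.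

The forecast differs from this: 33 %, with gamma as best and 43 % after zeta. Its ground for the choice: “Doubling the reagent helps in both pictures”.

The flask gives 21.9 %. The best change is gamma, worth 17 percentage points against 2.4 points for zeta, which reaches 24.3 %.

    reagent in the reaction phase ⇌ reagent in the second phase, rate k1*([reagent in the reaction phase] - [reagent in the second phase]/K1) per volume of the first phase (partition coefficient = 2.80, kL = 0.0575 s⁻¹)
    starting material + reagent in the reaction phase → target (k = 0.0727 M⁻¹ s⁻¹)
    2 starting material → homo dimer (k = 0.0196 M⁻¹ s⁻¹)

In this flask at 0.337 min, the homo dimer step uses starting material 2.9 times as fast as the target step. At 2.00 min this flask has 26 % of its starting material left, so the carried share gives 23.5 % of target against the 21.9 % found, and the loss was 74.0 %, less than we reckoned. In the neighbour flask charged with 0.65 M of starting material, 15 % of it is left at the same time, so the share gives 27.0 % of target. The computed result there is 25.5 %.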